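# Proposed total synthesis of (3R)-3-[2,4-dihydroxy-3-(3-methylbut-2-en-1-yl)phenyl]-7-hydroxy-5-methoxychroman-8-carbaldehyde (CNP0399843.1)

## Analysis of the target

The target 14 is a (3R)-isoflavan. It is a chroman made of the aromatic ring A (C4a, C5 to C8, C8a) and the dihydropyran ring C (O1, C2H2, C3H, C4H2), and it carries the aromatic ring B on C3. Ring A is pentasubstituted with every position different (5-OMe, 6-H, 7-OH, 8-CHO, O1 on C8a). Ring B is a resorcinol (2'-OH, 4'-OH) with a prenyl group on C3', wedged between the two hydroxyls. C3 is the only stereocentre. It is configurationally stable in the isoflavan, but its two ring arms differ only as CH2O and CH2Ar and no second stereocentre can relay information, so an external chiral element must set it. The sensitive groups are three: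
- the trisubstituted prenyl alkene, which forbids hydrogenation, hydrogenolysis of benzyl ethers and strong acid (it cyclises onto 2'-OH or 4'-OH);
- the electron-rich salicylaldehyde unit C7-OH/C8-CHO;
- the three free phenols.

The hard points are placing the formyl group on C8 rather than C6, both of which lie between two oxygen substituents, and the absolute configuration at C3. First feature: ring A without C4 and C2 is 2,6-dihydroxy-4-methoxybenzaldehyde 2, which has a time-averaged mirror plane through C8 and C5. O1/7-OH and C4a/C6 are therefore equivalent pairs, and an annulation on either side can give only the 8-formyl pattern. Second feature: C3 is the atom where C1' of ring B meets ring C, and C3–C4 is the site of a ring-A-conjugated (styrene-type) alkene in the 2H-chromene 5. That alkene takes up an aryl–metal bond with aryl on C3 and metal on benzylic C4, while C6'–H next to C1' is free for the 1,4-metal shift that ends such a hydroarylation.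

## Retrosynthetic reasoning

**14 to 13 (three O–CH2OMe bonds).** The three phenols are masked as MOM ethers.
- On ring B the MOM groups are also the directing groups that build the substitution pattern.
- On ring A the 7-OMOM group keeps the salicylaldehyde unit from chelating the catalyst of the key step.
- Benzyl ethers are excluded by the prenyl alkene.
- All three MOM groups fall in one mild acid step, so the end game is a single operation.

**13 to 5 + 12 (C3–C1', the key cut).** This is the only bond whose formation both joins the two aromatic halves and creates the sole stereocentre.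
- The cut gives two flat, achiral fragments of similar size: chromene 5 (rings A and C complete, formyl group in place) and boronic acid 12 (ring B complete, prenyl in place).
- No C4 oxygen has to be introduced and removed, no ring has to be closed next to the new stereocentre, and no hydrogenation is needed.
- The forward reaction must add aryl and H across C3=C4 with aryl on C3, on one face, and must leave the formyl group and the prenyl alkene alone.

**5 to 4 to 3 to 2 (C4–C4a, then the 7-O–MOM bond, then O1–C2).** Ring C is a three-carbon propargyl unit hung on one oxygen of 2 and folded onto the neighbouring ring carbon.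
- The two hydroxyls of 2 are equivalent, and the other ortho position of the ether oxygen carries the formyl group. Only one mono-ether and only one cyclisation product are therefore possible.
- The C8-versus-C6 formylation problem is removed without any regioselective aromatic substitution.

**2 to 1 (O–CH3 at C5).** The 4-OH of 1 is the only hydroxyl not hydrogen-bonded to the formyl group. It is also the most acidic one, so it can be methylated selectively. This restores a symmetric ring with the future 5-OMe in place.

**12 to 9 to 7 to 6 (C1'–B, then C3'–prenyl, then two O–MOM bonds).** Two successive directed ortho-metalations write the 1',2',3',4' pattern of ring B.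
- The first goes to the position between the two OMOM groups of 7 and takes a prenyl electrophile.
- The second goes to the only remaining position ortho to an OMOM group in 9 and takes boron.
- No electrophilic halogenation has to be run in the presence of the alkene.

## Alternatives that were turned down

**Alternative 1:** the textbook isoflavone route.
- Disconnection: C4–C4a as an acyl bond, C2 as a one-carbon unit, and C8–CHO cut last.
- Forward key step: isoflavone A1 is built by deoxybenzoin chemistry and reduced to the racemic isoflavanone A2, whose C3 is labile. Both enantiomers are funnelled by asymmetric transfer hydrogenation under dynamic kinetic resolution. The C4 oxygen is then removed to give isoflavan A3, which is formylated.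
- Reasons for rejection:
  - The formyl group enters last, on a ring in which C6 and C8 are both flanked by two oxygen donors, so the structure offers no bias.
  - The C4 carbonyl is introduced only to be deleted, which is an oxidation-level detour.
  - The chelated 5-OH must be methylated while 7-OH is protected.
  - The acidic acylation and ring closure are not compatible with the MOM groups and the prenyl group of ring B.
  - The dynamic step is attractive, but it builds no skeletal bond, and the sequence around it is clearly longer.

**Alternative 2:** auxiliary-controlled alkylation.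
- Disconnection: C3–C4 and O1–C2.
- Forward key step: Evans alkylation of the enolate of imide A4 with the benzylic bromide A5. The auxiliary is then removed reductively, the C8a oxygen is unmasked, and the ring is closed by a Mitsunobu reaction.
- Reasons for rejection:
  - A5 is a pentasubstituted arene that needs three different oxygen protecting groups and a masked aldehyde (the hydride step would reduce a free one). The symmetry of ring A is thrown away.
  - A4 needs a one-carbon homologation of ring B.
  - The auxiliary is stoichiometric.
  - Several operations follow the fragment union, one of them an SN2 closure next to an electron-rich β-aryl group.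

**Alternative 3:** ortho-quinone methide cycloaddition.
- Disconnection: C3–C4 and O1–C2 in one [4+2] step.
- Forward key step: the ortho-quinone methide A6, generated from 2 and a one-carbon aldehyde unit, undergoes an inverse-demand hetero-Diels–Alder reaction with enol ether A7. This gives the 2-methoxyisoflavan A8, which is then reduced ionically at C2.
- Merit: it keeps the symmetry advantage and closes ring C.
- Reasons for rejection:
  - A6 has an unsubstituted methylene terminus. It is short-lived and oligomerises.
  - A chiral controller has little grip on a CH2 terminus, and the E/Z purity of A7 would translate directly into the enantiomeric purity at C3.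
  - The extra oxygen at C2 must be removed with a silane and a Lewis acid in the presence of an electron-rich aryl aldehyde, MOM ethers and a prenyl phenol ether, all of which respond to the same conditions.
  - A7 costs more steps than 12.

Key step: step 8

Assumption: the (1R,4R) antipode of the diene ligand is taken to deliver ring B to the Si face of C3. If the sense of induction is the opposite, the (1S,4S) antipode is used in the same way.

## Route

Step 1
Reactants: 1 2,4,6-trihydroxybenzaldehyde
Product: 2 2,6-dihydroxy-4-methoxybenzaldehyde
Conditions: Me2SO4 (1.0 equiv), K2CO3 (1.0 equiv), acetone, rt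
Reagents that add atoms: dimethyl sulfate, COS(=O)(=O)OC
Why: Williamson-type O-methylation; the 4-OH is para to the formyl group, is the most acidic hydroxyl and is the only one not held in a hydrogen bond to the formyl oxygen, so one equivalent of the hard electrophile should go to O-4 and leave a symmetric product.

Step 2
Reactants: 2 2,6-dihydroxy-4-methoxybenzaldehyde
Product: 3 2-hydroxy-4-methoxy-6-(prop-2-yn-1-yloxy)benzaldehyde
Conditions: propargyl bromide (1.0 equiv), K2CO3 (1.1 equiv), acetone, 50 °C
Reagents that add atoms: propargyl bromide (3-bromoprop-1-yne), C#CCBr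
Why: Williamson etherification; the two hydroxyls of 2 are equivalent, so there is no regiochemical question, and the hydroxyl left in 3 is locked in a strong hydrogen bond to the formyl group and alkylates more slowly, which should hold the reaction at the mono-ether.

Step 3
Reactants: 3 2-hydroxy-4-methoxy-6-(prop-2-yn-1-yloxy)benzaldehyde
Product: 4 4-methoxy-2-(methoxymethoxy)-6-(prop-2-yn-1-yloxy)benzaldehyde
Conditions: MOMCl (1.5 equiv), K2CO3 (2 equiv), DMF, 0 °C to rt
Reagents that add atoms: chloromethyl methyl ether, COCCl
Why: Acetal protection of the acidic salicylaldehyde hydroxyl in a polar aprotic medium; the cap prevents chelation of rhodium by a salicylaldehyde anion in step 8 and leaves together with the ring-B MOM groups in step 9.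

Step 4
Reactants: 4 4-methoxy-2-(methoxymethoxy)-6-(prop-2-yn-1-yloxy)benzaldehyde
Product: 5 5-methoxy-7-(methoxymethoxy)-2H-chromene-8-carbaldehyde
Conditions: (Ph3P)AuNTf2 (3 mol %), CH2Cl2, rt
Reagents that add atoms: none
Why: Gold-catalysed 6-endo-dig intramolecular hydroarylation of an aryl propargyl ether to a 2H-chromene; only one position ortho to the ether oxygen is free because the other bears the formyl group, and that carbon is ortho, ortho and para to three oxygen donors, so a single chromene with the 5-OMe/7-O/8-CHO pattern should form.

Step 5
Reactants: 6 resorcinol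
Product: 7 1,3-bis(methoxymethoxy)benzene
Conditions: MOMCl (2.5 equiv), K2CO3 (3 equiv), DMF, 0 °C to rt
Reagents that add atoms: chloromethyl methyl ether, COCCl
Why: Routine double acetal protection of a phenol; the MOM groups serve as directing groups in steps 6 and 7 and withstand organolithium reagents and aqueous base.

Step 6
Reactants: 7 1,3-bis(methoxymethoxy)benzene
Product: 9 1,3-bis(methoxymethoxy)-2-(3-methylbut-2-en-1-yl)benzene, via aryllithium 8 (not isolated)
Conditions: n-BuLi (1.1 equiv), THF, 0 °C; then prenyl bromide, −78 °C to rt
Reagents that add atoms: prenyl bromide (1-bromo-3-methylbut-2-ene), CC(C)=CCBr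
Why: Directed ortho-metalation at C2, the position acidified and coordinated by both OMOM groups, followed by SN2 alkylation of aryllithium 8 at the primary carbon of the allylic bromide; this puts the prenyl group between the two oxygens without any selectivity problem.

Step 7
Reactants: 9 1,3-bis(methoxymethoxy)-2-(3-methylbut-2-en-1-yl)benzene
Product: 12 [2,4-bis(methoxymethoxy)-3-(3-methylbut-2-en-1-yl)phenyl]boronic acid, via aryllithium 10 (not isolated), via lithium borate 11 (not isolated)
Conditions: n-BuLi (1.2 equiv), TMEDA, THF, −20 to 0 °C; B(OiPr)3, −78 °C to rt; then 1 M HCl to pH 5–6, 0 °C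
Reagents that add atoms: triisopropyl borate, CC(C)OB(OC(C)C)OC(C)C; water, O
Why: Second directed ortho-metalation, guided by complexation of the base to an OMOM group, to one of the two equivalent positions ortho to OMOM, then borylation and hydrolysis of borate 11; the lithiated carbon becomes C1', so the 2'-O, 3'-prenyl, 4'-O order of ring B follows from the substrate.

Step 8
Reactants: 5 5-methoxy-7-(methoxymethoxy)-2H-chromene-8-carbaldehyde; 12 [2,4-bis(methoxymethoxy)-3-(3-methylbut-2-en-1-yl)phenyl]boronic acid
Product: 13 (3R)-3-[2,4-bis(methoxymethoxy)-3-(3-methylbut-2-en-1-yl)phenyl]-5-methoxy-7-(methoxymethoxy)-3,4-dihydro-2H-chromene-8-carbaldehyde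
Conditions: 12 (2.5 equiv), [RhCl(C2H4)2]2 (2.5 mol %), (1R,4R)-2,5-diphenylbicyclo[2.2.2]octa-2,5-diene (5.5 mol %), KOH (0.2 equiv), 1,4-dioxane/H2O (10:1), 60 °C
Reagents that add atoms: none
Why: The reaction type is the rhodium/chiral-diene-catalysed asymmetric hydroarylation of a 2H-chromene with an arylboronic acid, a known entry to 3-arylchromans, applied here to two fully dressed partners. KOH converts the chloride into the hydroxorhodium–diene complex (monovalent rhodium throughout), transmetalation with 12 gives the aryl–rhodium species, and the C3=C4 bond of 5 inserts syn, aryl to C3 and rhodium to C4, where ring A holds the metal as an η3-benzyl unit. Because the remaining C3–H is anti to rhodium, β-hydride elimination is shut off, and the cycle ends by a 1,4-shift of rhodium to C6', the only free ortho position of ring B, followed by protonolysis with water (or by direct protonolysis at C4), which returns the hydroxorhodium complex. No ring is closed: the step forms the C3–C1' bond, joins the two achiral halves and leaves the preformed ring C untouched. C3 is set in the insertion step by the C2-symmetric diene alone, which has to expose the Si face of C3 (C2 > C4 > H) to the aryl group to give 3R, and the flat substrate has no bias of its own to oppose this. Regioselectivity comes from the substrate, since conjugation with ring A favours benzylic rhodium at C4 and the reverse insertion lacks this stabilisation. The critical demand is chemoselectivity: the C8 formyl group is flanked by O1 and 7-OMOM and is deactivated by three oxygen donors (ortho, ortho, para), so 1,2-addition should be slow, the 7-OMOM cap prevents catalyst chelation, and the trisubstituted, unconjugated prenyl alkene should not insert. The excess of 12 offsets protodeboronation of this ortho-alkoxy boronic acid.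

Step 9
Reactants: 13 (3R)-3-[2,4-bis(methoxymethoxy)-3-(3-methylbut-2-en-1-yl)phenyl]-5-methoxy-7-(methoxymethoxy)-3,4-dihydro-2H-chromene-8-carbaldehyde
Product: 14 (3R)-3-[2,4-dihydroxy-3-(3-methylbut-2-en-1-yl)phenyl]-7-hydroxy-5-methoxy-3,4-dihydro-2H-chromene-8-carbaldehyde (target)
Conditions: conc. HCl (cat.), MeOH, 40 °C; aqueous work-up
Reagents that add atoms: none
Why: Acid-catalysed transacetalisation of three phenolic MOM ethers to methanol, the usual unmasking of MOM-protected prenylated phenols; the MOM group ortho to the formyl group is especially labile, any dimethyl acetal of the aldehyde reverts on aqueous work-up, and C3 carries no acidic hydrogen, so the configuration is retained.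

## Compound list

1 | 2,4,6-trihydroxybenzaldehyde | O=Cc1c(O)cc(O)cc1O | starting material
2 | 2,6-dihydroxy-4-methoxybenzaldehyde | COc1cc(O)c(C=O)c(O)c1 | intermediate
3 | 2-hydroxy-4-methoxy-6-(prop-2-yn-1-yloxy)benzaldehyde | C#CCOc1cc(OC)cc(O)c1C=O | intermediate
4 | 4-methoxy-2-(methoxymethoxy)-6-(prop-2-yn-1-yloxy)benzaldehyde | C#CCOc1cc(OC)cc(OCOC)c1C=O | intermediate
5 | 5-methoxy-7-(methoxymethoxy)-2H-chromene-8-carbaldehyde | COc1cc(OCOC)c(C=O)c2OCC=Cc12 | intermediate
6 | resorcinol | Oc1cccc(O)c1 | starting material
7 | 1,3-bis(methoxymethoxy)benzene | COCOc1cccc(OCOC)c1 | intermediate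
8 | [2,6-bis(methoxymethoxy)phenyl]lithium | [Li]c1c(OCOC)cccc1OCOC | intermediate
9 | 1,3-bis(methoxymethoxy)-2-(3-methylbut-2-en-1-yl)benzene | COCOc1cccc(OCOC)c1CC=C(C)C | intermediate
10 | [2,4-bis(methoxymethoxy)-3-(3-methylbut-2-en-1-yl)phenyl]lithium | [Li]c1ccc(OCOC)c(CC=C(C)C)c1OCOC | intermediate
11 | lithium [2,4-bis(methoxymethoxy)-3-(3-methylbut-2-en-1-yl)phenyl]triisopropoxyborate | [Li+].CC(C)O[B-](OC(C)C)(OC(C)C)c1ccc(OCOC)c(CC=C(C)C)c1OCOC | intermediate
12 | [2,4-bis(methoxymethoxy)-3-(3-methylbut-2-en-1-yl)phenyl]boronic acid | OB(O)c1ccc(OCOC)c(CC=C(C)C)c1OCOC | intermediate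
13 | (3R)-3-[2,4-bis(methoxymethoxy)-3-(3-methylbut-2-en-1-yl)phenyl]-5-methoxy-7-(methoxymethoxy)-3,4-dihydro-2H-chromene-8-carbaldehyde | COc1cc(OCOC)c(C=O)c2c1C[C@H](c1ccc(OCOC)c(CC=C(C)C)c1OCOC)CO2 | intermediate
14 | (3R)-3-[2,4-dihydroxy-3-(3-methylbut-2-en-1-yl)phenyl]-7-hydroxy-5-methoxy-3,4-dihydro-2H-chromene-8-carbaldehyde | COc1cc(O)c(C=O)c2c1C[C@H](c1ccc(O)c(CC=C(C)C)c1O)CO2 | target

## Step count and risk

Total step count: 9.
Longest linear sequence: 6 steps (steps 1, 2, 3, 4, 8, 9). The ring-B branch (steps 5, 6, 7) joins at step 8.

### Least certain steps

**Step 8 (key step).**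
- Most likely failure: the unactivated C3=C4 bond, flanked by the 5-OMe group, may insert slowly into an aryl–rhodium bond that carries an ortho OMOM group. Protodeboronation of 12 and 1,2-addition of the aryl group to the C8 formyl group could then overtake the hydroarylation.
- Second concern: erosion of facial selectivity with the ortho-substituted aryl group.
- Fallback: the bond is made by cross-coupling and the stereocentre by hydrogenation. It sets out from 4 and comes back at 13.
  - Base-mediated iodination of the terminal alkyne (NIS, DBU, MeCN, rt) leaves the alkoxy-substituted ring alone. It should give 2-[(3-iodoprop-2-yn-1-yl)oxy]-4-methoxy-6-(methoxymethoxy)benzaldehyde F1.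
  - Hydroarylation with 1,2-iodine shift follows, using (IPr)AuNTf2 (IPr = 1,3-bis(2,6-diisopropylphenyl)imidazol-2-ylidene) in 1,4-dioxane at 100 °C. It should give 3-iodo-5-methoxy-7-(methoxymethoxy)-2H-chromene-8-carbaldehyde F2.
  - Suzuki–Miyaura coupling of F2 with 12 (Pd(PPh3)4, K2CO3, dioxane/H2O), which tolerates the aldehyde, should give 3-[2,4-bis(methoxymethoxy)-3-(3-methylbut-2-en-1-yl)phenyl]-5-methoxy-7-(methoxymethoxy)-2H-chromene-8-carbaldehyde F3.
  - Asymmetric hydrogenation of F3 with [Ir(cod)(tBu-PHOX)]BArF (antipode chosen for 3R), stopped after one equivalent of H2, should give 13. It relies on the faster reduction of the aryl-conjugated C3=C4 bond relative to the purely alkyl-substituted prenyl alkene.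

**Step 7.**
- Most likely failure: competing deprotonation at the benzylic and allylic CH2 of the prenyl group of 9 instead of ring lithiation, and loss of boron from 12 during the acidic work-up.
- Fallback: the halogen is placed before the prenyl group. It sets out from 7 and comes back at 10.
  - Bromination with NBS in MeCN should give 1-bromo-2,4-bis(methoxymethoxy)benzene F4.
  - Deprotonation with LDA at −78 °C, which does not exchange bromine, occurs between the two OMOM groups. It should give [3-bromo-2,6-bis(methoxymethoxy)phenyl]lithium F5.
  - Alkylation of F5 with prenyl bromide should give 1-bromo-2,4-bis(methoxymethoxy)-3-(3-methylbut-2-en-1-yl)benzene F6.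
  - Bromine–lithium exchange on F6 with n-BuLi at −78 °C is faster than any deprotonation and delivers aryllithium 10. This is borylated as in step 7.

**Step 9.**
- Most likely failure: acid-catalysed addition of the liberated 2'-OH or 4'-OH to the prenyl alkene, which closes a 2,2-dimethylchroman ring once the phenols are free.
- Fallback: an acid-free two-stage cleavage through silyl ethers. It sets out from 13 and comes back at 14.
  - TMSOTf and 2,2'-bipyridyl in CH2Cl2 at 0 °C should exchange each aromatic MOM ether for a silyl ether under buffered conditions. This should give (3R)-5-methoxy-3-[3-(3-methylbut-2-en-1-yl)-2,4-bis(trimethylsilyloxy)phenyl]-7-(trimethylsilyloxy)-3,4-dihydro-2H-chromene-8-carbaldehyde F7.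
  - Addition of water hydrolyses F7 to 14 without free strong acid.

**Step 1.**
- Most likely failure: over-methylation at O-2 and C-methylation of the phloroglucinol ring, because the mono-anion is delocalised.
- Fallback: selectivity by chelation-directed cleavage instead of selective alkylation. It sets out from 1 and comes back at 2.
  - Exhaustive methylation (excess Me2SO4, K2CO3, acetone, reflux) should give 2,4,6-trimethoxybenzaldehyde F8.
  - Excess AlCl3 in CH2Cl2 binds to the formyl oxygen and removes only the two ortho methyl groups. This gives 2.

## Further compounds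

F1 | step 8 | 2-[(3-iodoprop-2-yn-1-yl)oxy]-4-methoxy-6-(methoxymethoxy)benzaldehyde | IC#CCOc1cc(OC)cc(OCOC)c1C=O
F2 | step 8 | 3-iodo-5-methoxy-7-(methoxymethoxy)-2H-chromene-8-carbaldehyde | COc1cc(OCOC)c(C=O)c2OCC(I)=Cc12
F3 | step 8 | 3-[2,4-bis(methoxymethoxy)-3-(3-methylbut-2-en-1-yl)phenyl]-5-methoxy-7-(methoxymethoxy)-2H-chromene-8-carbaldehyde | COc1cc(OCOC)c(C=O)c2OCC(=Cc12)c3ccc(OCOC)c(CC=C(C)C)c3OCOC
F4 | step 7 | 1-bromo-2,4-bis(methoxymethoxy)benzene | COCOc1ccc(Br)c(OCOC)c1
F5 | step 7 | [3-bromo-2,6-bis(methoxymethoxy)phenyl]lithium | [Li]c1c(OCOC)ccc(Br)c1OCOC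
F6 | step 7 | 1-bromo-2,4-bis(methoxymethoxy)-3-(3-methylbut-2-en-1-yl)benzene | COCOc1ccc(Br)c(OCOC)c1CC=C(C)C
F7 | step 9 | (3R)-5-methoxy-3-[3-(3-methylbut-2-en-1-yl)-2,4-bis(trimethylsilyloxy)phenyl]-7-(trimethylsilyloxy)-3,4-dihydro-2H-chromene-8-carbaldehyde | COc1cc(O[Si](C)(C)C)c(C=O)c2c1C[C@H](c1ccc(O[Si](C)(C)C)c(CC=C(C)C)c1O[Si](C)(C)C)CO2
F8 | step 1 | 2,4,6-trimethoxybenzaldehyde | COc1cc(OC)c(C=O)c(OC)c1
A1 | alternative 1 | 3-[2,4-bis(methoxymethoxy)-3-(3-methylbut-2-en-1-yl)phenyl]-5-methoxy-7-(methoxymethoxy)-4H-chromen-4-one | COc1cc(OCOC)cc2occ(-c3ccc(OCOC)c(CC=C(C)C)c3OCOC)c(=O)c12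
A2 | alternative 1 | racemic 3-[2,4-bis(methoxymethoxy)-3-(3-methylbut-2-en-1-yl)phenyl]-5-methoxy-7-(methoxymethoxy)chroman-4-one | COc1cc(OCOC)cc2OCC(c3ccc(OCOC)c(CC=C(C)C)c3OCOC)C(=O)c12
A3 | alternative 1 | (3R)-3-[2,4-bis(methoxymethoxy)-3-(3-methylbut-2-en-1-yl)phenyl]-5-methoxy-7-(methoxymethoxy)chroman | COc1cc(OCOC)cc2c1C[C@H](c1ccc(OCOC)c(CC=C(C)C)c1OCOC)CO2
A4 | alternative 2 | (4R)-4-benzyl-3-{2-[2,4-bis(methoxymethoxy)-3-(3-methylbut-2-en-1-yl)phenyl]acetyl}-1,3-oxazolidin-2-one | O=C(Cc1ccc(OCOC)c(CC=C(C)C)c1OCOC)N1[C@H](Cc2ccccc2)COC1=O
A5 | alternative 2 | 2-[3-(bromomethyl)-2-(tert-butyldimethylsilyloxy)-4-methoxy-6-(methoxymethoxy)phenyl]-1,3-dioxolane | BrCc1c(OC)cc(OCOC)c(C2OCCO2)c1O[Si](C)(C)C(C)(C)C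
A6 | alternative 3 | 2-hydroxy-4-methoxy-5-methylidene-6-oxocyclohexa-1,3-diene-1-carbaldehyde (ortho-quinone methide) | C=C1C(=O)C(C=O)=C(O)C=C1OC
A7 | alternative 3 | 1-[(E)-2-methoxyethenyl]-2,4-bis(methoxymethoxy)-3-(3-methylbut-2-en-1-yl)benzene | CO/C=C/c1ccc(OCOC)c(CC=C(C)C)c1OCOC
A8 | alternative 3 | (3R)-3-[2,4-bis(methoxymethoxy)-3-(3-methylbut-2-en-1-yl)phenyl]-7-hydroxy-2,5-dimethoxychroman-8-carbaldehyde (both configurations at C2) | COc1cc(O)c(C=O)c2c1C[C@H](c1ccc(OCOC)c(CC=C(C)C)c1OCOC)C(OC)O2
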